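**Retrosynthetic overview**
1. Caespitol 18 ⇐ silyl ether 17 ⇐ open-chain bromochloro diol 15. One operation closes ring A (cyclohexane) through the bond between its oxane-bearing CH and the CH2 next to CHBr, and ring B (oxane) through the O–C(quaternary) bond; no ring exists before this step.
2. Enabling feature: the secondary bromine on the CHBr carbon of ring A. In the open chain it sits β to the primary CH2–OTf, turns that carbon into a bromiranium electrophile, and must end antiperiplanar (equatorial) to the new ring bond. The 6E alkene lies five atoms from that CH2, and the tertiary OH on the CMe2 carbon lies six atoms from the alkene carbon that becomes the quaternary oxane carbon.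
3. 15 ⇐ (2Z)-allylic alcohol 14 by catalytic enantioselective anti-bromochlorination (Br at C2, Cl at C3).
4. 14 ⇐ epoxide 13 (bromide opening at C10) ⇐ mesylate 11 ⇐ aldol adduct 8 (C8 from a boron aldol reaction, C10 from an oxazaborolidine reduction).
5. 8 ⇐ enal 3 (from neryl acetate 1 by allylic oxidation) + silyloxy methyl ketone 5 (from hydroxy ketone 4).

Key step: step 11

Remark: open-chain intermediates are numbered along the dodecane chain from the acetate/primary-alcohol carbon (C1); the facial sense of each chiral reagent is assigned from its accepted transition-state model and is an assumption of the proposal.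

Step 1
Reactants: 1 neryl acetate, (2Z)-3,7-dimethylocta-2,6-dien-1-yl acetate
Product: 2 (2Z,6E)-8-hydroxy-3,7-dimethylocta-2,6-dien-1-yl acetate
Conditions: SeO2 (cat.), t-BuOOH, salicylic acid (cat.), CH2Cl2, 0 °C to rt
Reagents that add atoms: tert-butyl hydroperoxide, CC(C)(C)OO (terminal oxidant); selenium dioxide, O=[Se]=O (oxygen relay)
Why: Riley allylic oxidation (ene reaction, then [2,3]-sigmatropic shift) should attack the electron-rich terminal trisubstituted alkene at its E methyl group and leave the alkene deactivated by the allylic acetate alone, which fixes the 6E geometry.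

Step 2
Reactants: 2 (2Z,6E)-8-hydroxy-3,7-dimethylocta-2,6-dien-1-yl acetate
Product: 3 (2Z,6E)-3,7-dimethyl-8-oxoocta-2,6-dien-1-yl acetate
Conditions: Cu(MeCN)4OTf (cat.), 2,2'-bipyridine, TEMPO, N-methylimidazole, air, MeCN, rt
Reagents that add atoms: none
Why: Copper/nitroxyl aerobic oxidation is selective for primary allylic alcohols, stops at the aldehyde and should keep the E geometry of the enal.

Step 3
Reactants: 4 3-hydroxy-3-methylbutan-2-one
Product: 5 3-methyl-3-[(trimethylsilyl)oxy]butan-2-one
Conditions: Me3SiCl, Et3N, DMAP (cat.), CH2Cl2, 0 °C to rt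
Reagents that add atoms: chlorotrimethylsilane, C[Si](C)(C)Cl
Why: Silylation of the tertiary alcohol masks the hydroxyl for the boron aldol reaction with a group that the basic methanolysis of step 8 removes again.

Step 4
Reactants: 5 3-methyl-3-[(trimethylsilyl)oxy]butan-2-one; 3 (2Z,6E)-3,7-dimethyl-8-oxoocta-2,6-dien-1-yl acetate
Product: 8 (2Z,6E,8R)-8-hydroxy-3,7,11-trimethyl-10-oxo-11-[(trimethylsilyl)oxy]dodeca-2,6-dien-1-yl acetate, via enol diisopinocampheylborinate 6 (not isolated), via boron aldolate 7 (not isolated)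
Conditions: (−)-Ipc2BCl [from (+)-α-pinene], Et3N, Et2O, 0 °C; then 3, −78 to −20 °C; then H2O2, MeOH, pH 7 buffer
Reagents that add atoms: none
Why: Boron-mediated asymmetric aldol reaction of a methyl ketone, in which the enol borinate (only the methyl side can enolise) adds through a cyclic six-membered transition state to the Re face of the enal under control of the isopinocampheyl groups and sets C8 as R; any minor enantiomer becomes a separable diastereomer after step 6.

Step 5
Reactants: 8 (2Z,6E,8R)-8-hydroxy-3,7,11-trimethyl-10-oxo-11-[(trimethylsilyl)oxy]dodeca-2,6-dien-1-yl acetate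
Product: 9 (2Z,6E,8R)-8-[(tert-butyldimethylsilyl)oxy]-3,7,11-trimethyl-10-oxo-11-[(trimethylsilyl)oxy]dodeca-2,6-dien-1-yl acetate
Conditions: TBSOTf, 2,6-lutidine, CH2Cl2, −78 °C
Reagents that add atoms: tert-butyldimethylsilyl trifluoromethanesulfonate, CC(C)(C)[Si](C)(C)OS(=O)(=O)C(F)(F)F
Why: Low-temperature silylation with the silyl triflate should outrun retro-aldol cleavage or β-elimination and installs a non-participating group on the C8 oxygen that lasts to the end.

Step 6
Reactants: 9 (2Z,6E,8R)-8-[(tert-butyldimethylsilyl)oxy]-3,7,11-trimethyl-10-oxo-11-[(trimethylsilyl)oxy]dodeca-2,6-dien-1-yl acetate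
Product: 10 (2Z,6E,8R,10R)-8-[(tert-butyldimethylsilyl)oxy]-10-hydroxy-3,7,11-trimethyl-11-[(trimethylsilyl)oxy]dodeca-2,6-dien-1-yl acetate
Conditions: (S)-Me-CBS [(S)-1-methyl-3,3-diphenyltetrahydro-1H,3H-pyrrolo[1,2-c][1,3,2]oxazaborole] (cat.), catecholborane, toluene, −78 °C
Reagents that add atoms: none
Why: Corey–Bakshi–Shibata reduction, in which the catalyst binds the ketone anti to the bulky C(CH3)2OSiMe3 group and delivers hydride to one face, sets C10 as R under reagent control; catecholborane at low temperature should spare the alkenes and the acetate.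

Step 7
Reactants: 10 (2Z,6E,8R,10R)-8-[(tert-butyldimethylsilyl)oxy]-10-hydroxy-3,7,11-trimethyl-11-[(trimethylsilyl)oxy]dodeca-2,6-dien-1-yl acetate
Product: 11 (2Z,6E,8R,10R)-8-[(tert-butyldimethylsilyl)oxy]-10-[(methylsulfonyl)oxy]-3,7,11-trimethyl-11-[(trimethylsilyl)oxy]dodeca-2,6-dien-1-yl acetate
Conditions: MsCl, Et3N, CH2Cl2, 0 °C
Reagents that add atoms: methanesulfonyl chloride, CS(=O)(=O)Cl
Why: Mesylation through sulfene tolerates the hindered secondary alcohol and prepares C10 for intramolecular displacement with the configuration unchanged.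

Step 8
Reactants: 11 (2Z,6E,8R,10R)-8-[(tert-butyldimethylsilyl)oxy]-10-[(methylsulfonyl)oxy]-3,7,11-trimethyl-11-[(trimethylsilyl)oxy]dodeca-2,6-dien-1-yl acetate
Product: 13 (2Z,6E,8R)-8-[(tert-butyldimethylsilyl)oxy]-9-[(2S)-3,3-dimethyloxiran-2-yl]-3,7-dimethylnona-2,6-dien-1-ol, via hydroxy mesylate 12 (not isolated)
Conditions: K2CO3, MeOH, rt
Reagents that add atoms: none
Why: Methanolysis should remove the acetate and the tertiary trimethylsilyl ether, after which the tertiary alkoxide displaces the mesylate in a 3-exo-tet Williamson closure with inversion at C10 to give the (S)-epoxide, the secondary TBS ether being stable.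

Step 9
Reactants: 13 (2Z,6E,8R)-8-[(tert-butyldimethylsilyl)oxy]-9-[(2S)-3,3-dimethyloxiran-2-yl]-3,7-dimethylnona-2,6-dien-1-ol
Product: 14 (2Z,6E,8R,10R)-10-bromo-8-[(tert-butyldimethylsilyl)oxy]-3,7,11-trimethyldodeca-2,6-diene-1,11-diol
Conditions: Li2NiBr4, THF, 0 °C to rt
Reagents that add atoms: dilithium tetrabromonickelate, [Li+].[Li+].Br[Ni-2](Br)(Br)Br
Why: SN2 epoxide opening by soft bromide should occur at the less substituted carbon C10 with inversion, which returns C10 to R and frees the tertiary alcohol that later becomes the oxane oxygen.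

Step 10
Reactants: 14 (2Z,6E,8R,10R)-10-bromo-8-[(tert-butyldimethylsilyl)oxy]-3,7,11-trimethyldodeca-2,6-diene-1,11-diol
Product: 15 (2S,3S,6E,8R,10R)-2,10-dibromo-8-[(tert-butyldimethylsilyl)oxy]-3-chloro-3,7,11-trimethyldodec-6-ene-1,11-diol
Conditions: NBS, ClTi(OiPr)3, chiral tridentate Schiff-base ligand from 3,5-di-tert-butylsalicylaldehyde and an enantiopure 1,2-amino alcohol (cat., enantiomer giving 2S,3S), hexanes, −20 °C
Reagents that add atoms: N-bromosuccinimide, O=C1CCC(=O)N1Br; chlorotitanium triisopropoxide, CC(C)O[Ti](Cl)(OC(C)C)OC(C)C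
Why: Titanium-mediated catalytic enantioselective bromochlorination of an allylic alcohol, in which the titanium-bound allylic alkoxide directs bromenium to C2 and chloride to the tertiary C3 in an anti addition across the 2Z alkene, with the ligand choosing the face to give 2S,3S; the C6 alkene has no free allylic hydroxyl and should not be engaged.

Step 11
Reactants: 15 (2S,3S,6E,8R,10R)-2,10-dibromo-8-[(tert-butyldimethylsilyl)oxy]-3-chloro-3,7,11-trimethyldodec-6-ene-1,11-diol
Product: 17 (2R,3R,5R)-5-bromo-2-[(1S,3S,4S)-3-bromo-4-chloro-4-methylcyclohexyl]-3-[(tert-butyldimethylsilyl)oxy]-2,6,6-trimethyloxane, via primary triflate 16 (not isolated)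
Conditions: Tf2O, 2,6-di-tert-butyl-4-methylpyridine, CH2Cl2, −78 °C; then (CF3)2CHOH, −78 to 0 °C
Reagents that add atoms: none
Why: Proposed new method: chemoselective triflation of the primary alcohol gives 16, whose C2 bromine displaces triflate from the rear to form a C1/C2 bromiranium ion; the 6E alkene opens this ion at the primary carbon C1 while the tertiary C11 hydroxyl adds to C7 on the opposite alkene face, so one anti addition forms the ring A C–C bond and the ring B C–O bond, the closest known reaction types being the stereospecific generation of bromiranium ions from activated β-bromo alcohols with capture by a tethered alkene and the sulfonate-initiated cation–olefin cyclisation terminated by a hydroxyl group. Ring A closes 6-endo with respect to the bromiranium ring and exo with respect to the alkene, and ring B closes by 6-exo attack of oxygen on C7. The new CH stereocentre of ring A (S) should follow from the chair in which the bromine, which must be antiperiplanar to the forming C1–C6 bond, is equatorial, so that chlorine and the alkene carbon C7 are equatorial as well and only the C3 methyl is axial. The quaternary oxane carbon (R) should follow from anti addition across the E alkene and from the oxane chair with the C10 bromine equatorial and the C8 silyloxy group axial, out of line with the developing p orbital at C7. The step needs attack at C1 and not C2 of the bromiranium ion, which the quaternary, chlorine-bearing C3 should secure by shielding and deactivating C2, and it needs the tertiary chloride and the tertiary alcohol to survive activation, which low temperature, one equivalent of anhydride and the hindered base should secure.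

Step 12
Reactants: 17 (2R,3R,5R)-5-bromo-2-[(1S,3S,4S)-3-bromo-4-chloro-4-methylcyclohexyl]-3-[(tert-butyldimethylsilyl)oxy]-2,6,6-trimethyloxane
Product: 18 caespitol, (2R,3R,5R)-5-bromo-2-[(1S,3S,4S)-3-bromo-4-chloro-4-methylcyclohexyl]-2,6,6-trimethyloxan-3-ol
Conditions: HF·pyridine, pyridine, THF, 0 °C to rt
Reagents that add atoms: none
Why: Fluoride-mediated desilylation under non-basic conditions should cleave the hindered secondary silyl ether without elimination of the secondary bromides or the tertiary chloride.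

**Compound list**
1 | neryl acetate, (2Z)-3,7-dimethylocta-2,6-dien-1-yl acetate | CC(=O)OC/C=C(C)\CCC=C(C)C | starting material
2 | (2Z,6E)-8-hydroxy-3,7-dimethylocta-2,6-dien-1-yl acetate | CC(=O)OC/C=C(C)\CC/C=C(\C)CO | intermediate
3 | (2Z,6E)-3,7-dimethyl-8-oxoocta-2,6-dien-1-yl acetate | CC(=O)OC/C=C(C)\CC/C=C(\C)C=O | intermediate
4 | 3-hydroxy-3-methylbutan-2-one | CC(=O)C(C)(C)O | starting material
5 | 3-methyl-3-[(trimethylsilyl)oxy]butan-2-one | CC(=O)C(C)(C)O[Si](C)(C)C | intermediate
6 | enol diisopinocampheylborinate of 5 (isopinocampheyl groups from (+)-α-pinene) | C=C(OB([C@@H]1C[C@@H]2C[C@H]([C@H]1C)C2(C)C)[C@@H]1C[C@@H]2C[C@H]([C@H]1C)C2(C)C)C(C)(C)O[Si](C)(C)C | intermediate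
7 | boron aldolate, 8-O-diisopinocampheylboryl derivative of 8 | CC(=O)OC/C=C(C)\CC/C=C(\C)[C@H](OB([C@@H]1C[C@@H]2C[C@H]([C@H]1C)C2(C)C)[C@@H]1C[C@@H]2C[C@H]([C@H]1C)C2(C)C)CC(=O)C(C)(C)O[Si](C)(C)C | intermediate
8 | (2Z,6E,8R)-8-hydroxy-3,7,11-trimethyl-10-oxo-11-[(trimethylsilyl)oxy]dodeca-2,6-dien-1-yl acetate | CC(=O)OC/C=C(C)\CC/C=C(\C)[C@H](O)CC(=O)C(C)(C)O[Si](C)(C)C | intermediate
9 | (2Z,6E,8R)-8-[(tert-butyldimethylsilyl)oxy]-3,7,11-trimethyl-10-oxo-11-[(trimethylsilyl)oxy]dodeca-2,6-dien-1-yl acetate | CC(=O)OC/C=C(C)\CC/C=C(\C)[C@H](O[Si](C)(C)C(C)(C)C)CC(=O)C(C)(C)O[Si](C)(C)C | intermediate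
10 | (2Z,6E,8R,10R)-8-[(tert-butyldimethylsilyl)oxy]-10-hydroxy-3,7,11-trimethyl-11-[(trimethylsilyl)oxy]dodeca-2,6-dien-1-yl acetate | CC(=O)OC/C=C(C)\CC/C=C(\C)[C@H](O[Si](C)(C)C(C)(C)C)C[C@@H](O)C(C)(C)O[Si](C)(C)C | intermediate
11 | (2Z,6E,8R,10R)-8-[(tert-butyldimethylsilyl)oxy]-10-[(methylsulfonyl)oxy]-3,7,11-trimethyl-11-[(trimethylsilyl)oxy]dodeca-2,6-dien-1-yl acetate | CC(=O)OC/C=C(C)\CC/C=C(\C)[C@H](O[Si](C)(C)C(C)(C)C)C[C@@H](OS(C)(=O)=O)C(C)(C)O[Si](C)(C)C | intermediate
12 | hydroxy mesylate, (2Z,6E,8R,10R)-8-[(tert-butyldimethylsilyl)oxy]-1,11-dihydroxy-3,7,11-trimethyldodeca-2,6-dien-10-yl methanesulfonate | OC/C=C(C)\CC/C=C(\C)[C@H](O[Si](C)(C)C(C)(C)C)C[C@@H](OS(C)(=O)=O)C(C)(C)O | intermediate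
13 | (2Z,6E,8R)-8-[(tert-butyldimethylsilyl)oxy]-9-[(2S)-3,3-dimethyloxiran-2-yl]-3,7-dimethylnona-2,6-dien-1-ol | OC/C=C(C)\CC/C=C(\C)[C@H](O[Si](C)(C)C(C)(C)C)C[C@@H]1OC1(C)C | intermediate
14 | (2Z,6E,8R,10R)-10-bromo-8-[(tert-butyldimethylsilyl)oxy]-3,7,11-trimethyldodeca-2,6-diene-1,11-diol | OC/C=C(C)\CC/C=C(\C)[C@H](O[Si](C)(C)C(C)(C)C)C[C@@H](Br)C(C)(C)O | intermediate
15 | (2S,3S,6E,8R,10R)-2,10-dibromo-8-[(tert-butyldimethylsilyl)oxy]-3-chloro-3,7,11-trimethyldodec-6-ene-1,11-diol | OC[C@H](Br)[C@@](C)(Cl)CC/C=C(\C)[C@H](O[Si](C)(C)C(C)(C)C)C[C@@H](Br)C(C)(C)O | intermediate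
16 | primary triflate, (2S,3S,6E,8R,10R)-2,10-dibromo-8-[(tert-butyldimethylsilyl)oxy]-3-chloro-11-hydroxy-3,7,11-trimethyldodec-6-en-1-yl trifluoromethanesulfonate | FC(F)(F)S(=O)(=O)OC[C@H](Br)[C@@](C)(Cl)CC/C=C(\C)[C@H](O[Si](C)(C)C(C)(C)C)C[C@@H](Br)C(C)(C)O | intermediate
17 | (2R,3R,5R)-5-bromo-2-[(1S,3S,4S)-3-bromo-4-chloro-4-methylcyclohexyl]-3-[(tert-butyldimethylsilyl)oxy]-2,6,6-trimethyloxane | CC1(C)O[C@](C)([C@H]2CC[C@](C)(Cl)[C@@H](Br)C2)[C@H](O[Si](C)(C)C(C)(C)C)C[C@H]1Br | intermediate
18 | caespitol, (2R,3R,5R)-5-bromo-2-[(1S,3S,4S)-3-bromo-4-chloro-4-methylcyclohexyl]-2,6,6-trimethyloxan-3-ol | CC1(C)O[C@](C)([C@H]2CC[C@](C)(Cl)[C@@H](Br)C2)[C@H](O)C[C@H]1Br | target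

Total step count: 12. Longest linear sequence: 11 steps (steps 1, 2 and 4 to 12, from neryl acetate 1).

**Steps most likely to fail**

Step 11 (proposed new method). The bromiranium ion may be opened at C2 instead of C1, with a 1,2-bromine shift and five-membered ring closure. The tertiary chloride may ionise, the tertiary alcohol may be triflated, or the two chair preferences may not reinforce each other, giving poor facial selectivity at the alkene. The fallback uses known chemistry, sets out from 14 and comes back at 17. The primary allylic alcohol of 14 would be phosphorylated selectively (ClP(O)(OEt)2, pyridine, CH2Cl2, 0 °C) to the diethyl phosphate of 14, F1. Ionisation of this 2Z allylic phosphate in buffered (CF3)2CHOH (2,6-lutidine, 0 °C) would give the cisoid allyl cation, which closes ring A onto the 6E alkene in the known head-initiated cyclisation of neryl-type esters; capture at C7 by the tertiary hydroxyl would give (2R,3R,5R)-5-bromo-3-[(tert-butyldimethylsilyl)oxy]-2,6,6-trimethyl-2-[(1S)-4-methylcyclohex-3-en-1-yl]oxane, F2. Anti addition of BrCl (Et4N+ BrCl2−, CH2Cl2, −78 °C) to the ring alkene of F2 would then install bromine at the secondary and chlorine at the tertiary carbon. Compound 17, the trans-diequatorial adduct, would have to be separated from the trans-diaxial adduct formed through the other bromonium ion, and this is the weakness of the fallback.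

Step 9. Bromide may attack the tertiary epoxide carbon, or the Lewis-acidic metal may induce rearrangement of the epoxide to a carbonyl compound. The fallback sets out from 9 and comes back at 14. Reduction of 9 with the (R)-oxazaborolidine and catecholborane would give the 10S epimer of 10, (2Z,6E,8R,10S)-8-[(tert-butyldimethylsilyl)oxy]-10-hydroxy-3,7,11-trimethyl-11-[(trimethylsilyl)oxy]dodeca-2,6-dien-1-yl acetate, F3. Mild acid methanolysis (PPTS, MeOH, 0 °C) would remove only the trimethylsilyl group and give the diol (2Z,6E,8R,10S)-8-[(tert-butyldimethylsilyl)oxy]-10,11-dihydroxy-3,7,11-trimethyldodeca-2,6-dien-1-yl acetate, F4. Formation of the cyclic orthoacetate (MeC(OMe)3, PPTS) and treatment with acetyl bromide would open the acetoxonium ion by bromide at the secondary carbon with inversion, giving (2Z,6E,8R,10R)-10-bromo-8-[(tert-butyldimethylsilyl)oxy]-3,7,11-trimethyldodeca-2,6-diene-1,11-diyl diacetate, F5. Reductive removal of both acetates (i-Bu2AlH, CH2Cl2, −78 °C) avoids base, which would close the bromohydrin to an epoxide, and would give 14.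

Step 10. Face selection by the catalyst may be poor on this Z alkene, the free tertiary hydroxyl may bind titanium and slow the directed pathway, or bromenium may be diverted to the C6 alkene. The fallback sets out from 14 and comes back at 15. It gives up catalyst control: the ligand-free, hydroxyl-directed bromochlorination (NBS, ClTi(OiPr)3, hexanes/CH2Cl2, −20 °C) keeps the regiochemistry and the anti addition and would give 15 together with its 2R,3R diastereomer, (2R,3R,6E,8R,10R)-2,10-dibromo-8-[(tert-butyldimethylsilyl)oxy]-3-chloro-3,7,11-trimethyldodec-6-ene-1,11-diol, F6. The two would be separated by chromatography. If they do not separate at this stage, the mixture would be taken through step 11 and the separation done on the rigid bicyclic products, where all stereocentres sit close together.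

**Further compounds**
F1 | step 11 | diethyl (2Z,6E,8R,10R)-10-bromo-8-[(tert-butyldimethylsilyl)oxy]-11-hydroxy-3,7,11-trimethyldodeca-2,6-dien-1-yl phosphate | CCOP(=O)(OCC)OC/C=C(C)\CC/C=C(\C)[C@H](O[Si](C)(C)C(C)(C)C)C[C@@H](Br)C(C)(C)O
F2 | step 11 | (2R,3R,5R)-5-bromo-3-[(tert-butyldimethylsilyl)oxy]-2,6,6-trimethyl-2-[(1S)-4-methylcyclohex-3-en-1-yl]oxane | CC1(C)O[C@](C)([C@H]2CCC(C)=CC2)[C@H](O[Si](C)(C)C(C)(C)C)C[C@H]1Br
F3 | step 9 | (2Z,6E,8R,10S)-8-[(tert-butyldimethylsilyl)oxy]-10-hydroxy-3,7,11-trimethyl-11-[(trimethylsilyl)oxy]dodeca-2,6-dien-1-yl acetate | CC(=O)OC/C=C(C)\CC/C=C(\C)[C@H](O[Si](C)(C)C(C)(C)C)C[C@H](O)C(C)(C)O[Si](C)(C)C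
F4 | step 9 | (2Z,6E,8R,10S)-8-[(tert-butyldimethylsilyl)oxy]-10,11-dihydroxy-3,7,11-trimethyldodeca-2,6-dien-1-yl acetate | CC(=O)OC/C=C(C)\CC/C=C(\C)[C@H](O[Si](C)(C)C(C)(C)C)C[C@H](O)C(C)(C)O
F5 | step 9 | (2Z,6E,8R,10R)-10-bromo-8-[(tert-butyldimethylsilyl)oxy]-3,7,11-trimethyldodeca-2,6-diene-1,11-diyl diacetate | CC(=O)OC/C=C(C)\CC/C=C(\C)[C@H](O[Si](C)(C)C(C)(C)C)C[C@@H](Br)C(C)(C)OC(C)=O
F6 | step 10 | (2R,3R,6E,8R,10R)-2,10-dibromo-8-[(tert-butyldimethylsilyl)oxy]-3-chloro-3,7,11-trimethyldodec-6-ene-1,11-diol | OC[C@@H](Br)[C@](C)(Cl)CC/C=C(\C)[C@H](O[Si](C)(C)C(C)(C)C)C[C@@H](Br)C(C)(C)O
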